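## Retrosynthetic overview

1. Target 35 ⇐ diol 33 (acetylation, desilylation) ⇐ B-alkyl Suzuki coupling (C12–C13) of iodide 27 with Z-iodoalkene 30; 7α-OH/C8=C17 ⇐ 7α,8α-epoxide 23 (trivalent titanium); C9–C11 ⇐ Johnson–Claisen rearrangement of 7β-allylic alcohol 20.
2. Ring B (closed last, C8–C9) ⇐ aldol condensation of a C7 ethyl ketone with the C9 aldehyde on a ring A precursor; C2 is inverted (Mitsunobu) before this closure.
3. Ring A with its C2 oxygen and its C5–C6–C7 arm ⇐ Baeyer–Villiger cleavage of the temporary C2–C7 bond of bicyclo[2.2.2]octanone 11.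
4. 11 ⇐ one-flask double Michael addition (C2–C3, then C4–C5) of the α′-dienolate of (S)-4-cyano-4-methylcyclohexenone 7 to methyl methacrylate 8. Ring order: temporary cyclohexenone ring (C2, C7, C6, C5, C10, C1), then ring A (as two bridges of the bicycle), then ring B.
5. Enabling feature: in ring A the oxygen-bearing C2 and the ring-fusion carbon C5 are 1,4-related, and C5 carries the C6–C7 arm whose end C7 is also oxygenated. Tying C7 back to C2 as a ketone makes ring A (bridges C1–C10 and C3–C4, bridgeheads C2 and C5) part of a bicyclo[2.2.2]octan-2-one, the adduct of a cyclohexenone dienolate (C2–C7–C6–C5) and a methacrylate (C3=C4).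

Key step: step 5

Remark on names: labdane numbering is used throughout (C18 = 4α-CH3, C19 = 4β carbon, C20 = 10β-CH3); α/β give the face in the usual drawing of the final decalin, also for monocyclic and bicyclic precursors.

Assumption: in step 1 the antipode of the PhTRAP ligand is chosen that delivers the (R)-adduct 3; if needed, enantiomeric purity is raised by crystallisation of 11 or 12.

## Route

Step 1
Reactants: 1 ethyl 2-cyanopropanoate; 2 but-3-en-2-one
Product: 3 ethyl (2R)-2-cyano-2-methyl-5-oxohexanoate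
Conditions: RhH(CO)(PPh3)3 (1 mol %), PhTRAP (1.1 mol %), benzene, 3 °C
Reagents that add atoms: none
Why: Catalytic asymmetric Michael addition of an α-cyano ester to a vinyl ketone through a rhodium cyano-enolate held by the trans-chelating chiral diphosphine, which differentiates the enolate faces and sets the quaternary carbon (future C10).

Step 2
Reactants: 3 ethyl (2R)-2-cyano-2-methyl-5-oxohexanoate
Product: 4 (2R)-5-hydroxy-2-(hydroxymethyl)-2-methylhexanenitrile (both C5 epimers)
Conditions: LiBH4 (2.5 equiv), THF, 0 °C to rt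
Reagents that add atoms: none
Why: Borohydride reduction of the ketone and of the cyano-activated ester leaves the nitrile intact; the quaternary centre cannot epimerise and the new carbinol centre is removed again in step 3.

Step 3
Reactants: 4 (2R)-5-hydroxy-2-(hydroxymethyl)-2-methylhexanenitrile
Product: 5 (2R)-2-formyl-2-methyl-5-oxohexanenitrile
Conditions: Dess–Martin periodinane (2.5 equiv), NaHCO3, CH2Cl2, rt
Reagents that add atoms: none
Why: Dess–Martin oxidation of both alcohols under buffered conditions; the α-cyano aldehyde is quaternary and configurationally fixed.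

Step 4
Reactants: 5 (2R)-2-formyl-2-methyl-5-oxohexanenitrile
Product: 7 (S)-1-methyl-4-oxocyclohex-2-ene-1-carbonitrile, via aldol 6 (not isolated)
Conditions: p-TsOH·H2O (5 mol %), toluene, reflux, Dean–Stark
Reagents that add atoms: none
Why: Intramolecular aldol condensation in which only the methyl group of the ketone can close a six-membered ring on the non-enolisable aldehyde, followed by dehydration to the conjugated enone; the quaternary centre is untouched.

Step 5
Reactants: 7 (S)-1-methyl-4-oxocyclohex-2-ene-1-carbonitrile; 8 methyl methacrylate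
Product: 11 methyl 7-cyano-2,7-dimethyl-5-oxobicyclo[2.2.2]octane-2-carboxylate (bridgeheads C5 and C2; CO2Me on C4 and CH3 on C10 both syn to the C6–C7 ketone bridge), via lithium dienolate 9 (not isolated), via ester enolate 10 (not isolated)
Conditions: LDA (LiN(i-Pr)2, 1.05 equiv), THF, −78 °C; then 8 (1.2 equiv), −78 °C to rt; AcOH quench
Reagents that add atoms: none
Why: LDA removes an α′ hydrogen at C2 to give the cross-conjugated dienolate 9, which adds through C2 to the CH2 terminus of the methacrylate (C2–C3); the resulting ester enolate 10 then adds to the enone β-carbon (C4–C5) to give the ketone enolate of 11. The closest known reaction type is the aprotic double Michael reaction (anionic [4+2] annulation) of cyclohexenone kinetic enolates with acrylates to bicyclo[2.2.2]octan-2-ones. The second Michael addition is 6-exo-trig with respect to ring A (C1–C5, C10) and 6-endo-trig with respect to the temporary C2–C3–C4–C5–C6–C7 ring. C2 and C5 are fixed as bridgeheads, which places the C7 carbonyl on C2 and the C6 methylene on C5 on the same side of ring A; C4 is set by a lithium-bridged compact transition state that holds the ester enolate oxygen over the enone oxygen, so CO2Me (C19) ends syn to the ketone bridge and CH3 (C18) points to the C1–C10 bridge. The configuration relative to C10 follows from closure on the face carrying the slim nitrile: the first Michael addition is reversible (ketone enolate to less stable ester enolate), and closure on the methyl face would press C18 against C20. The step needs α′- rather than γ-enolisation (secured by the quaternary C10), conjugate rather than carbonyl addition (low temperature, ester enolate on enone), and ring closure faster than acrylate oligomerisation (intramolecular closure, only a slight excess of 8).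

Step 6
Reactants: 11 methyl 7-cyano-2,7-dimethyl-5-oxobicyclo[2.2.2]octane-2-carboxylate
Product: 12 methyl 6-cyano-6,9-dimethyl-3-oxo-2-oxabicyclo[3.2.2]nonane-9-carboxylate (lactone oxygen between C7 and C2)
Conditions: mCPBA (1.5 equiv), NaHCO3, CH2Cl2, 0 °C to rt
Reagents that add atoms: 3-chloroperoxybenzoic acid, OOC(=O)c1cccc(Cl)c1
Why: Baeyer–Villiger oxidation in which the more substituted bridgehead carbon C2 migrates in preference to the C6 methylene and with retention, so oxygen enters the temporary C2–C7 bond (2β-oxygen) and C7 becomes a lactone carbonyl; nitrile and ester are inert.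

Step 7
Reactants: 12 Baeyer–Villiger lactone
Product: 14 methyl 10α-cyano-2β-hydroxy-4α,10β-dimethyl-5β-(2-oxobutyl)cyclohexane-4β-carboxylate (ring A; H-5 α), via Weinreb amide 13 (not isolated)
Conditions: MeNH(OMe)·HCl (1.5 equiv), EtMgBr (6 equiv), THF, −20 to 0 °C; aq NH4Cl
Reagents that add atoms: ethylmagnesium bromide, CC[Mg]Br
Why: One-flask Weinreb sequence in which the magnesium amide opens the unhindered lactone (not the hindered quaternary C19 ester or the tertiary nitrile) to amide 13, whose chelated adduct with EtMgBr releases the ethyl ketone (C8, C17) only on work-up.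

Step 8
Reactants: 14 ring A hydroxy ethyl ketone nitrile
Product: 15 methyl 10α-formyl-2β-hydroxy-4α,10β-dimethyl-5β-(2-oxobutyl)cyclohexane-4β-carboxylate
Conditions: Raney Ni, NaH2PO2·H2O, pyridine/AcOH/H2O (2:1:1), 45 °C
Reagents that add atoms: water, O
Why: Raney nickel/hypophosphite transfer reduction of the nitrile stops at the aldimine, which hydrolyses in the aqueous acetic acid to the C9 aldehyde; ketone, ester and alcohol are tolerated and no stereocentre is touched.

Step 9
Reactants: 15 ring A hydroxy keto aldehyde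
Product: 16 methyl 10α-formyl-4α,10β-dimethyl-2α-(4-nitrobenzoyloxy)-5β-(2-oxobutyl)cyclohexane-4β-carboxylate
Conditions: PPh3 (2 equiv), DIAD (2 equiv), 4-nitrobenzoic acid (2 equiv), toluene, 0 °C to rt
Reagents that add atoms: 4-nitrobenzoic acid, OC(=O)c1ccc(cc1)[N+](=O)[O-]
Why: Mitsunobu esterification with an acidic carboxylic acid inverts C2 by SN2 displacement of the oxyphosphonium group to the required 2α configuration; at this monocyclic stage the ring can still flip, so the leaving group is not locked between the two syn-axial groups that flank it in the decalin.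

Step 10
Reactants: 16 ring A nitrobenzoate keto aldehyde
Product: 18 methyl 2α-hydroxy-7-oxo-11,12,13,14,15,16-hexanorlabd-8-en-19-oate (trans-decalin; H-5 α), via hydroxy keto aldehyde 17 (not isolated)
Conditions: NaOMe (0.5 equiv), MeOH, 0 to 45 °C
Reagents that add atoms: none
Why: Methoxide transesterifies the nitrobenzoate and promotes the intramolecular aldol condensation of the ethyl ketone (C8) with the non-enolisable aldehyde (C9), which can only close six-membered ring B; C5 and C10 are already fixed, so the fusion is trans, and the 2α-alkoxide is trans to the C19 ester and cannot lactonise.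

Step 11
Reactants: 18 decalin hydroxy enone
Product: 19 methyl 2α-(tert-butyldimethylsilyloxy)-7-oxo-11,12,13,14,15,16-hexanorlabd-8-en-19-oate
Conditions: TBSCl, imidazole, DMF, rt
Reagents that add atoms: tert-butyldimethylsilyl chloride, CC(C)(C)[Si](C)(C)Cl
Why: Standard silylation of the unhindered equatorial secondary alcohol, giving a group that survives all later basic, reducing and organometallic steps.

Step 12
Reactants: 19 silyl ether enone
Product: 20 methyl 2α-(tert-butyldimethylsilyloxy)-7β-hydroxy-11,12,13,14,15,16-hexanorlabd-8-en-19-oate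
Conditions: NaBH4, CeCl3·7H2O, MeOH, −40 °C
Reagents that add atoms: none
Why: Luche 1,2-reduction in which hydride adds axially from the α face, giving the pseudo-equatorial 7β-alcohol needed for chirality transfer in step 13; the hindered ester is untouched.

Step 13
Reactants: 20 7β-allylic alcohol
Product: 22 12-ethyl 19-methyl 2α-(tert-butyldimethylsilyloxy)-13,14,15,16-tetranorlabd-7-ene-12,19-dioate (H-9 α), via ketene acetal 21 (not isolated)
Conditions: MeC(OEt)3 (10 equiv), EtCO2H (cat.), xylene, 140 °C, EtOH distilled off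
Reagents that add atoms: triethyl orthoacetate, CC(OCC)(OCC)OCC
Why: Johnson–Claisen rearrangement in which the ketene acetal 21 rearranges suprafacially, delivering the acetate chain (C11, C12) from the 7β-oxygen to the β face of C9 and moving the double bond to C7–C8.

Step 14
Reactants: 22 Δ7 diester
Product: 23 12-ethyl 19-methyl 2α-(tert-butyldimethylsilyloxy)-7α,8α-epoxy-13,14,15,16-tetranorlabdane-12,19-dioate
Conditions: mCPBA, NaHCO3, CH2Cl2, 0 °C
Reagents that add atoms: 3-chloroperoxybenzoic acid, OOC(=O)c1cccc(Cl)c1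
Why: Prilezhaev epoxidation of the trisubstituted ring alkene from the α face, the β face being screened by the axial C20 methyl and the C9 side chain; this sets the α oxygen at C7.

Step 15
Reactants: 23 7α,8α-epoxide
Product: 24 12-ethyl 19-methyl 2α-(tert-butyldimethylsilyloxy)-7α-hydroxy-13,14,15,16-tetranorlabd-8(17)-ene-12,19-dioate
Conditions: Cp2TiCl2 (2.5 equiv), Mn dust (8 equiv), THF, rt; cold dilute aqueous acid work-up
Reagents that add atoms: none
Why: Trivalent titanium (Cp2TiCl) opens the epoxide homolytically to the tertiary C8 radical with the titanium alkoxide left on C7, and hydrogen abstraction by a second Cp2TiCl from the unhindered C17 methyl gives the exocyclic alkene (epoxide-to-allylic-alcohol isomerisation of the Nugent–RajanBabu type); C7 keeps its α oxygen and esters are inert.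

Step 16
Reactants: 24 7α-allylic alcohol
Product: 25 12-ethyl 19-methyl 2α,7α-bis(tert-butyldimethylsilyloxy)-13,14,15,16-tetranorlabd-8(17)-ene-12,19-dioate
Conditions: TBSOTf, 2,6-lutidine, CH2Cl2, −78 to 0 °C
Reagents that add atoms: tert-butyldimethylsilyl triflate, CC(C)(C)[Si](C)(C)OS(=O)(=O)C(F)(F)F
Why: The silyl triflate protects the hindered axial allylic alcohol so that it takes no part in the iodination and acetylation that follow.

Step 17
Reactants: 25 bis-silyl ether diester
Product: 26 2α,7α-bis(tert-butyldimethylsilyloxy)-13,14,15,16-tetranorlabd-8(17)-ene-12,19-diol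
Conditions: LiAlH4, THF, 0 °C
Reagents that add atoms: none
Why: Hydride reduction of both esters to primary alcohols (C12 and the C19 hydroxymethyl of the target); silyl ethers and the alkene are stable.

Step 18
Reactants: 26 12,19-diol
Product: 27 2α,7α-bis(tert-butyldimethylsilyloxy)-12-iodo-13,14,15,16-tetranorlabd-8(17)-en-19-ol
Conditions: I2, PPh3, imidazole, CH2Cl2, 0 °C
Reagents that add atoms: iodine, II
Why: Appel iodination is selective for the unhindered primary C12 alcohol because the neopentyl-type C19 oxyphosphonium cannot be displaced by iodide.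

Step 19
Reactants: 28 but-2-yn-1-ol
Product: 30 (Z)-3-iodobut-2-en-1-ol, via alkenylalanate 29 (not isolated)
Conditions: NaAlH2(OCH2CH2OMe)2 (Red-Al), THF, 0 °C to rt; EtOAc; then I2, −78 to 0 °C
Reagents that add atoms: iodine, II
Why: Hydroxyl-directed trans-hydroalumination places aluminium on C3 (chelate 29) and iodinolysis with retention gives the Z-iodoalkene, which fixes the 13Z geometry.

Step 20
Reactants: 27 C12 iodide; 30 (Z)-3-iodobut-2-en-1-ol
Product: 33 2α,7α-bis(tert-butyldimethylsilyloxy)labda-8(17),13Z-diene-15,19-diol, via alkyllithium 31 (not isolated), via borinate 32 (not isolated)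
Conditions: t-BuLi (3.2 equiv), Et2O, −78 °C; B-methoxy-9-BBN (3.5 equiv), THF, −78 °C to rt; then 30, Pd(dppf)Cl2 (5 mol %), AsPh3, K3PO4 (3 M aq), DMF, rt
Reagents that add atoms: none
Why: Lithium–iodine exchange, trapping as the B-alkyl-9-BBN borinate and B-alkyl Suzuki–Miyaura coupling form C12–C13 with retention of the alkene geometry; the free hydroxyls are carried as alkoxides.

Step 21
Reactants: 33 15,19-diol
Product: 34 2α,7α-bis(tert-butyldimethylsilyloxy)labda-8(17),13Z-diene-15,19-diyl diacetate
Conditions: Ac2O, pyridine, DMAP (cat.), CH2Cl2, 0 °C to rt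
Reagents that add atoms: acetic anhydride, CC(=O)OC(C)=O
Why: Acylation of the only two free hydroxyls, both primary, installs both acetates in one operation.

Step 22
Reactants: 34 bis-silyl ether diacetate
Product: 35 2α,7α-dihydroxylabda-8(17),13Z-diene-15,19-diyl diacetate (CNP0171158.2)
Conditions: HF·pyridine, pyridine, THF, 0 °C to rt
Reagents that add atoms: none
Why: Buffered fluoride cleaves both secondary silyl ethers while the primary and allylic acetates and the alkene geometry are unaffected.

## Compound list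

1 | ethyl 2-cyanopropanoate | CCOC(=O)C(C)C#N | starting material
2 | but-3-en-2-one (methyl vinyl ketone) | CC(=O)C=C | starting material
3 | ethyl (2R)-2-cyano-2-methyl-5-oxohexanoate | CCOC(=O)[C@@](C)(C#N)CCC(C)=O | intermediate
4 | (2R)-5-hydroxy-2-(hydroxymethyl)-2-methylhexanenitrile (both C5 epimers) | OC[C@@](C)(C#N)CCC(C)O | intermediate
5 | (2R)-2-formyl-2-methyl-5-oxohexanenitrile | O=C[C@@](C)(C#N)CCC(C)=O | intermediate
6 | 2-hydroxy-1-methyl-4-oxocyclohexane-1-carbonitrile, aldol (carbinol epimers) | C[C@@]1(C#N)C(O)CC(=O)CC1 | intermediate (not isolated)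
7 | (S)-1-methyl-4-oxocyclohex-2-ene-1-carbonitrile | C[C@@]1(C#N)C=CC(=O)CC1 | intermediate
8 | methyl methacrylate | C=C(C)C(=O)OC | starting material
9 | lithium α′-dienolate of 7 | C[C@@]1(C#N)C=CC(O[Li])=CC1 | intermediate (not isolated)
10 | lithium ester enolate after the first Michael addition (C2–C3 formed) | C[C@@]1(C#N)C=CC(=O)[C@H](CC(C)=C(OC)O[Li])C1 | intermediate (not isolated)
11 | methyl 7-cyano-2,7-dimethyl-5-oxobicyclo[2.2.2]octane-2-carboxylate (CO2Me and 7-CH3 syn to the ketone bridge) | O=C1C[C@H]2[C@@](C)(C(=O)OC)C[C@@H]1C[C@]2(C)C#N | intermediate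
12 | methyl 6-cyano-6,9-dimethyl-3-oxo-2-oxabicyclo[3.2.2]nonane-9-carboxylate | O=C1C[C@H]2[C@@](C)(C(=O)OC)C[C@@H](O1)C[C@]2(C)C#N | intermediate
13 | Weinreb amide of the opened lactone (2β-OH) | CON(C)C(=O)C[C@H]1[C@@](C)(C(=O)OC)C[C@@H](O)C[C@]1(C)C#N | intermediate (not isolated)
14 | methyl 10α-cyano-2β-hydroxy-4α,10β-dimethyl-5β-(2-oxobutyl)cyclohexane-4β-carboxylate | CCC(=O)C[C@H]1[C@@](C)(C(=O)OC)C[C@@H](O)C[C@]1(C)C#N | intermediate
15 | methyl 10α-formyl-2β-hydroxy-4α,10β-dimethyl-5β-(2-oxobutyl)cyclohexane-4β-carboxylate | CCC(=O)C[C@H]1[C@@](C)(C(=O)OC)C[C@@H](O)C[C@]1(C)C=O | intermediate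
16 | methyl 10α-formyl-4α,10β-dimethyl-2α-(4-nitrobenzoyloxy)-5β-(2-oxobutyl)cyclohexane-4β-carboxylate | CCC(=O)C[C@H]1[C@@](C)(C(=O)OC)C[C@H](OC(=O)c2ccc(cc2)[N+](=O)[O-])C[C@]1(C)C=O | intermediate
17 | methyl 10α-formyl-2α-hydroxy-4α,10β-dimethyl-5β-(2-oxobutyl)cyclohexane-4β-carboxylate | CCC(=O)C[C@H]1[C@@](C)(C(=O)OC)C[C@H](O)C[C@]1(C)C=O | intermediate (not isolated)
18 | methyl 2α-hydroxy-7-oxo-11,12,13,14,15,16-hexanorlabd-8-en-19-oate | CC1=C[C@@]2(C)C[C@@H](O)C[C@](C)(C(=O)OC)[C@@H]2CC1=O | intermediate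
19 | methyl 2α-(tert-butyldimethylsilyloxy)-7-oxo-11,12,13,14,15,16-hexanorlabd-8-en-19-oate | CC1=C[C@@]2(C)C[C@@H](O[Si](C)(C)C(C)(C)C)C[C@](C)(C(=O)OC)[C@@H]2CC1=O | intermediate
20 | methyl 2α-(tert-butyldimethylsilyloxy)-7β-hydroxy-11,12,13,14,15,16-hexanorlabd-8-en-19-oate | CC1=C[C@@]2(C)C[C@@H](O[Si](C)(C)C(C)(C)C)C[C@](C)(C(=O)OC)[C@@H]2C[C@@H]1O | intermediate
21 | 7β-O-(1-ethoxyvinyl) ketene acetal of 20 | CC1=C[C@@]2(C)C[C@@H](O[Si](C)(C)C(C)(C)C)C[C@](C)(C(=O)OC)[C@@H]2C[C@@H]1OC(=C)OCC | intermediate (not isolated)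
22 | 12-ethyl 19-methyl 2α-(tert-butyldimethylsilyloxy)-13,14,15,16-tetranorlabd-7-ene-12,19-dioate | CC1=CC[C@H]2[C@@](C)(C(=O)OC)C[C@H](O[Si](C)(C)C(C)(C)C)C[C@]2(C)[C@H]1CC(=O)OCC | intermediate
23 | 12-ethyl 19-methyl 2α-(tert-butyldimethylsilyloxy)-7α,8α-epoxy-13,14,15,16-tetranorlabdane-12,19-dioate | C[C@@]12O[C@@H]1C[C@H]3[C@@](C)(C(=O)OC)C[C@H](O[Si](C)(C)C(C)(C)C)C[C@]3(C)[C@H]2CC(=O)OCC | intermediate
24 | 12-ethyl 19-methyl 2α-(tert-butyldimethylsilyloxy)-7α-hydroxy-13,14,15,16-tetranorlabd-8(17)-ene-12,19-dioate | C=C1[C@H](O)C[C@H]2[C@@](C)(C(=O)OC)C[C@H](O[Si](C)(C)C(C)(C)C)C[C@]2(C)[C@H]1CC(=O)OCC | intermediate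
25 | 12-ethyl 19-methyl 2α,7α-bis(tert-butyldimethylsilyloxy)-13,14,15,16-tetranorlabd-8(17)-ene-12,19-dioate | C=C1[C@H](O[Si](C)(C)C(C)(C)C)C[C@H]2[C@@](C)(C(=O)OC)C[C@H](O[Si](C)(C)C(C)(C)C)C[C@]2(C)[C@H]1CC(=O)OCC | intermediate
26 | 2α,7α-bis(tert-butyldimethylsilyloxy)-13,14,15,16-tetranorlabd-8(17)-ene-12,19-diol | C=C1[C@H](O[Si](C)(C)C(C)(C)C)C[C@H]2[C@@](C)(CO)C[C@H](O[Si](C)(C)C(C)(C)C)C[C@]2(C)[C@H]1CCO | intermediate
27 | 2α,7α-bis(tert-butyldimethylsilyloxy)-12-iodo-13,14,15,16-tetranorlabd-8(17)-en-19-ol | C=C1[C@H](O[Si](C)(C)C(C)(C)C)C[C@H]2[C@@](C)(CO)C[C@H](O[Si](C)(C)C(C)(C)C)C[C@]2(C)[C@H]1CCI | intermediate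
28 | but-2-yn-1-ol | CC#CCO | starting material
29 | sodium cyclic alkenylalanate from 28 and Red-Al | CC1=CCO[Al-]1(OCCOC)OCCOC.[Na+] | intermediate (not isolated)
30 | (Z)-3-iodobut-2-en-1-ol | C/C(I)=C/CO | intermediate
31 | C12 alkyllithium (19-lithium alkoxide) from 27 | C=C1[C@H](O[Si](C)(C)C(C)(C)C)C[C@H]2[C@@](C)(CO[Li])C[C@H](O[Si](C)(C)C(C)(C)C)C[C@]2(C)[C@H]1CC[Li] | intermediate (not isolated)
32 | lithium B-alkyl-B-methoxy-9-BBN borinate from 31 | C=C1[C@H](O[Si](C)(C)C(C)(C)C)C[C@H]2[C@@](C)(CO[Li])C[C@H](O[Si](C)(C)C(C)(C)C)C[C@]2(C)[C@H]1CC[B-]3(OC)C4CCCC3CCC4.[Li+] | intermediate (not isolated)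
33 | 2α,7α-bis(tert-butyldimethylsilyloxy)labda-8(17),13Z-diene-15,19-diol | C=C1[C@H](O[Si](C)(C)C(C)(C)C)C[C@H]2[C@@](C)(CO)C[C@H](O[Si](C)(C)C(C)(C)C)C[C@]2(C)[C@H]1CC/C(C)=C\CO | intermediate
34 | 2α,7α-bis(tert-butyldimethylsilyloxy)labda-8(17),13Z-diene-15,19-diyl diacetate | C=C1[C@H](O[Si](C)(C)C(C)(C)C)C[C@H]2[C@@](C)(COC(C)=O)C[C@H](O[Si](C)(C)C(C)(C)C)C[C@]2(C)[C@H]1CC/C(C)=C\COC(C)=O | intermediate
35 | 2α,7α-dihydroxylabda-8(17),13Z-diene-15,19-diyl diacetate (CNP0171158.2) | C=C1[C@H](O)C[C@H]2[C@@](C)(COC(C)=O)C[C@H](O)C[C@]2(C)[C@H]1CC/C(C)=C\COC(C)=O | target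

## Step count and risks

Total step count: 22. Longest linear sequence: 21 (steps 1–18 and 20–22; step 19 is a one-step side branch).

Steps most likely to fail:

Step 5 (key step). The ring closure at the congested C4–C5 bond (quaternary C4 next to quaternary C10) may lose out to protonation at the open Michael stage or to anionic oligomerisation of the methacrylate, and facial (C10) or endo (C4) control may erode. Fallback, leaving the anionic manifold: enone 7 is converted with TBSOTf and Et3N in CH2Cl2 at 0 °C into the silyl dienol ether (S)-4-(tert-butyldimethylsilyloxy)-1-methylcyclohexa-2,4-diene-1-carbonitrile F1. F1 is heated with 8 (neat, 130 °C, sealed tube, radical inhibitor, or 1.2 GPa at rt) in a concerted Diels–Alder reaction, with the ortho regiochemistry of 2-silyloxydienes and addition anti to the C10 methyl, to give the bicyclic silyl enol ether methyl 5-(tert-butyldimethylsilyloxy)-7-cyano-2,7-dimethylbicyclo[2.2.2]oct-5-ene-2-carboxylate F2. HF in MeCN should then release keto ester 11, where the route is rejoined; a C4 epimer, should it form, would be separated at 11.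

Step 9. The oxyphosphonium intermediate may undergo E2 elimination to ring A olefins, or the SN2 displacement at C2 may not proceed. Fallback, separating activation from displacement: 15 is converted with Tf2O and pyridine in CH2Cl2 at −20 °C into the 2β-triflate methyl 10α-formyl-4α,10β-dimethyl-5β-(2-oxobutyl)-2β-(trifluoromethylsulfonyloxy)cyclohexane-4β-carboxylate F3. Displacement with CsOAc and 18-crown-6 in toluene at 50 °C (a small, weakly basic carboxylate on a pre-formed sulfonate) should give the inverted 2α-acetate methyl 2α-acetoxy-10α-formyl-4α,10β-dimethyl-5β-(2-oxobutyl)cyclohexane-4β-carboxylate F4. Under the conditions of step 10 F4 loses its acetate and cyclises, and the route is rejoined at 18.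

Step 13. Orthoester exchange at the hindered 7β-alcohol may be slow, and acid at 140 °C may cause 1,4-elimination to a ring B diene before the [3,3] shift. Fallback, moving to the low-temperature enolate manifold (Ireland–Claisen): 20 is acetylated (Ac2O, DMAP, pyridine) to the 7β-acetate methyl 7β-acetoxy-2α-(tert-butyldimethylsilyloxy)-11,12,13,14,15,16-hexanorlabd-8-en-19-oate F5. LDA and TMSCl in THF/HMPA at −78 °C give the trimethylsilyl ketene acetal of F5, F6. On warming to rt F6 rearranges suprafacially to the trimethylsilyl ester of the C12 acid, F7, which is hydrolysed on work-up to 2α-(tert-butyldimethylsilyloxy)-19-methoxy-19-oxo-13,14,15,16-tetranorlabd-7-en-12-oic acid F8. Esterification with EtI and K2CO3 in DMF gives 22, where the route is rejoined.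

## Further compounds

F1 | step 5 | (S)-4-(tert-butyldimethylsilyloxy)-1-methylcyclohexa-2,4-diene-1-carbonitrile | C[C@@]1(C#N)C=CC(O[Si](C)(C)C(C)(C)C)=CC1
F2 | step 5 | methyl 5-(tert-butyldimethylsilyloxy)-7-cyano-2,7-dimethylbicyclo[2.2.2]oct-5-ene-2-carboxylate | CC(C)(C)[Si](C)(C)OC1=C[C@H]2[C@@](C)(C(=O)OC)C[C@@H]1C[C@]2(C)C#N
F3 | step 9 | methyl 10α-formyl-4α,10β-dimethyl-5β-(2-oxobutyl)-2β-(trifluoromethylsulfonyloxy)cyclohexane-4β-carboxylate | CCC(=O)C[C@H]1[C@@](C)(C(=O)OC)C[C@@H](OS(=O)(=O)C(F)(F)F)C[C@]1(C)C=O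
F4 | step 9 | methyl 2α-acetoxy-10α-formyl-4α,10β-dimethyl-5β-(2-oxobutyl)cyclohexane-4β-carboxylate | CCC(=O)C[C@H]1[C@@](C)(C(=O)OC)C[C@H](OC(C)=O)C[C@]1(C)C=O
F5 | step 13 | methyl 7β-acetoxy-2α-(tert-butyldimethylsilyloxy)-11,12,13,14,15,16-hexanorlabd-8-en-19-oate | CC1=C[C@@]2(C)C[C@@H](O[Si](C)(C)C(C)(C)C)C[C@](C)(C(=O)OC)[C@@H]2C[C@@H]1OC(C)=O
F6 | step 13 | trimethylsilyl ketene acetal of F5 | CC1=C[C@@]2(C)C[C@@H](O[Si](C)(C)C(C)(C)C)C[C@](C)(C(=O)OC)[C@@H]2C[C@@H]1OC(=C)O[Si](C)(C)C
F7 | step 13 | 19-methyl 12-trimethylsilyl 2α-(tert-butyldimethylsilyloxy)-13,14,15,16-tetranorlabd-7-ene-12,19-dioate | CC1=CC[C@H]2[C@@](C)(C(=O)OC)C[C@H](O[Si](C)(C)C(C)(C)C)C[C@]2(C)[C@H]1CC(=O)O[Si](C)(C)C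
F8 | step 13 | 2α-(tert-butyldimethylsilyloxy)-19-methoxy-19-oxo-13,14,15,16-tetranorlabd-7-en-12-oic acid | CC1=CC[C@H]2[C@@](C)(C(=O)OC)C[C@H](O[Si](C)(C)C(C)(C)C)C[C@]2(C)[C@H]1CC(=O)O
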